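The 3 questions ask how far winter and summer get towards a limit within their times.

common to all: coupling partner 0.315 M; free catalyst 3.1 mM

| charge | substrate | temperature | remark | time |
|---|---|---|---|---|
| south-west | 0.32 M | 20 °C | run made earlier |  |
| south | 0.47 M | 45 °C | run made earlier |  |
| winter | 0.63 M |  | at 25 °C throughout | 40 h |
| summer | 0.63 M |  | at 25 °C until 2.5 h, from then on at 65 °C | 12 h |

| run | time / h | product / % |
|---|---|---|
| south-west | 2.00 | 6.3 |
| south-west | 5.00 | 14.3 |
| south-west | 10.0 | 28.5 |
| south-west | 15.0 | 39.9 |
| south | 0.333 | 5.3 |
| south | 1.00 | 15.6 |
| south | 2.00 | 27.8 |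
| south | 6.00 | 56.6 |

(scatter of a reading: 0.5 percentage points)

- which of the two ends with the higher amount of product, in percent of the substrate charged ("neither" if they lie within 2 percentage points) (winter / summer / neither)
- product at the end, in percent of the substrate charged, winter
- product at the end, in percent of the substrate charged, summer

- the numbers in the tables scatter with a standard deviation of 0.5 percentage points

The main step consumes one coupling partner per substrate and makes one product. In winter and in summer the coupling partner is therefore the limiting reagent, and product in percent of the substrate charged stops at the ceiling, the charge c(coupling partner) over the charge c(substrate), 50.0%. With this step and no rate yet counted, both flasks stand at the ceiling.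

Adding a rate, taken as first order in coupling partner with constant k, gives the closed form: product = ceiling × (1 − exp(−∫k dt)). The last reading of each run gives k as 0.0347 h⁻¹ at 20 °C and 0.310 h⁻¹ at 45 °C. A straight line of ln k against temperature then gives 0.0537 h⁻¹ at 25 °C and roughly 1.79 h⁻¹ at 65 °C. Winter collects an integral of 2.15, which lowers its number to 44.2%. Summer collects 17.2, so if its catalyst survives the heat, summer stays at 50.0%.

The rest of the chemistry shows in the south run, whose k read from the first reading is 0.247 h⁻¹, less than the value from the last. The constant thus shifts within the south run, and substrate and temperature differ together between the two runs, so the winter number stays an estimate. This reckoning commits to summer, ahead by 5.8 points.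

The forecast also says summer, with 39.5% for winter from its rate law integrated over 40 h, and 49.5% for summer, where “then 65 °C should finish it”. The simulated flasks end at 49.3% in winter and 50.0% in summer, so the answer is neither.

    2 catalyst intermediate A ⇌ resting dimer, settled at all times (K = 265 L mol⁻¹, ΔH = −19.0 kJ mol⁻¹)
    substrate + free catalyst → catalyst intermediate A (k = 0.446 L mol⁻¹ min⁻¹, Ea = 57.0 kJ mol⁻¹)
    catalyst intermediate C → free catalyst + product (k = 11.4 min⁻¹, Ea = 87.0 kJ mol⁻¹)
    coupling partner + catalyst intermediate A ⇌ catalyst intermediate B (K = 6.60 L mol⁻¹, k = 2.20 L mol⁻¹ min⁻¹, Ea = 43.0 kJ mol⁻¹, ΔH = −33.0 kJ mol⁻¹)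
    catalyst intermediate B → catalyst intermediate C (k = 0.553 min⁻¹, Ea = 88.0 kJ mol⁻¹)
    (constants at 25 °C)

Summer lies on the ceiling of 50.0%, with 0% of its coupling partner left at 12.0 h. Winter ends 5.1 points above the reckoned 44.2%, with 1.42% of its coupling partner left at 40.0 h. The same quotient, taken on a neighbour of summer charged with 0.19 M of coupling partner and otherwise unchanged, gives a ceiling of 30.2%. That neighbour ends at 30.2% of product, with 69% of its substrate left unbound.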